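**Retrosynthetic overview** (hydroazulene numbering: C1/C3 carbinols, C3a/C8a ring fusion, C4/C8 esters, C6 methyl)
1. Target ⇐ tetraol 21 by site-selective bis-angeloylation; 21 ⇐ hydroxy-enedione 19 by two hydroxyl-directed anti reductions (C1, then C8).
2. Seven-membered ring, formed last: ring-closing metathesis (C6=C7) of crotonyl ketone / methallyl carbinol 18.
3. C4–C5 by chelation-controlled Barbier methallylation of aldehyde 17; C8a methyl by alkylation of the 2-acylcyclopentanone enolate.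
4. Key bond C3a–C4: Giese addition of the 1,3-dioxolan-2-yl radical (masked formyl, acyl-anion polarity) to the β-carbon of 2-enoylcyclopentenone 10.
5. Five-membered ring present from the start: (S)-4-silyloxycyclopentenone 1 → i-Pr addition, oxidation-state swap, α-iodination, carbonylative Stille coupling.

Assumption: the SMILES is taken as drawn (cis-fused, 1R,3S,3aR,4R,8R,8aR); enone 1, stannane 8 (E/Z mixtures serve equally) and angelic acid are treated as commercial.

**Step 1**
Reactants: 1 (4S)-4-{[tert-butyl(dimethyl)silyl]oxy}cyclopent-2-en-1-one; 2 isopropylmagnesium chloride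
Product: 3 (1S,4S)-4-{[tert-butyl(dimethyl)silyl]oxy}-1-(propan-2-yl)cyclopent-2-en-1-ol
Conditions: i-PrMgCl, CeCl3, THF, −78 °C; aq. NH4Cl
Reagents that add atoms: isopropylmagnesium chloride, CC(C)[Mg]Cl
Why: Imamoto organocerium 1,2-addition (cerium suppresses enolisation and 1,4-addition) occurs anti to the bulky 4-OTBS group, so the new tertiary carbinol (later C3) has OH cis to OTBS.

**Step 2**
Reactants: 3 (1S,4S)-4-{[tert-butyl(dimethyl)silyl]oxy}-1-(propan-2-yl)cyclopent-2-en-1-ol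
Product: 4 (1S,4S)-1-(propan-2-yl)cyclopent-2-ene-1,4-diol
Conditions: TBAF, THF, 0 °C to rt
Reagents that add atoms: none
Why: Fluoride-induced desilylation frees the secondary allylic alcohol without touching either stereocentre.

**Step 3**
Reactants: 4 (1S,4S)-1-(propan-2-yl)cyclopent-2-ene-1,4-diol
Product: 5 (4S)-4-hydroxy-4-(propan-2-yl)cyclopent-2-en-1-one
Conditions: MnO2, CH2Cl2, rt
Reagents that add atoms: none
Why: MnO2 allylic oxidation converts only the secondary allylic alcohol to the enone, erasing the now redundant carbinol centre and leaving the (S)-tertiary carbinol as the sole stereocentre.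

**Step 4**
Reactants: 5 (4S)-4-hydroxy-4-(propan-2-yl)cyclopent-2-en-1-one; 6 iodine
Product: 7 (4S)-4-hydroxy-2-iodo-4-(propan-2-yl)cyclopent-2-en-1-one
Conditions: I2, pyridine, CH2Cl2, 0 °C to rt
Reagents that add atoms: iodine, II
Why: Johnson α-iodination of an enone (pyridine 1,4-addition, enolate iodination, elimination) is reliable for 4,4-disubstituted cycloalkenones and creates no stereocentre.

**Step 5**
Reactants: 7 (4S)-4-hydroxy-2-iodo-4-(propan-2-yl)cyclopent-2-en-1-one; 8 tributyl[(1E)-prop-1-en-1-yl]stannane; 9 carbon monoxide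
Product: 10 (4S)-2-[(2E)-but-2-enoyl]-4-hydroxy-4-(propan-2-yl)cyclopent-2-en-1-one
Conditions: Pd2(dba)3 (cat.), AsPh3, CO (3 bar), NMP, 45 °C
Reagents that add atoms: tributyl[(1E)-prop-1-en-1-yl]stannane, C/C=C/[Sn](CCCC)(CCCC)CCCC; carbon monoxide, [C-]#[O+]
Why: Carbonylative Stille coupling (oxidative addition, CO insertion, transmetalation, reductive elimination) gives the 2-enoyl enone, an alkylidene 1,3-diketone, without forming a stereocentre.

**Step 6**
Reactants: 10 (4S)-2-[(2E)-but-2-enoyl]-4-hydroxy-4-(propan-2-yl)cyclopent-2-en-1-one; 11 1,3-dioxolane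
Product: 12 (2S,3S,4S)-2-[(2E)-but-2-enoyl]-3-(1,3-dioxolan-2-yl)-4-hydroxy-4-(propan-2-yl)cyclopentan-1-one (largely enolised; C2 is labile)
Conditions: (n-Bu4N)4W10O32 (2 mol %), 1,3-dioxolane/MeCN, 390 nm LED, rt
Reagents that add atoms: 1,3-dioxolane, C1COCO1
Why: Decatungstate hydrogen-atom transfer generates the nucleophilic 1,3-dioxolan-2-yl radical, a masked formyl (acyl-anion-type) unit, which adds in a Giese reaction to the doubly activated ring β-carbon in preference to the singly activated crotonyl group and anti to the isopropyl group (cis to OH), fixing the future C3a centre.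

**Step 7**
Reactants: 12 (2S,3S,4S)-2-[(2E)-but-2-enoyl]-3-(1,3-dioxolan-2-yl)-4-hydroxy-4-(propan-2-yl)cyclopentan-1-one; 13 iodomethane
Product: 14 (2R,3S,4S)-2-[(2E)-but-2-enoyl]-3-(1,3-dioxolan-2-yl)-4-hydroxy-2-methyl-4-(propan-2-yl)cyclopentan-1-one
Conditions: MeI, K2CO3 (1.2 equiv), acetone, 0 °C to rt
Reagents that add atoms: iodomethane, CI
Why: C-Alkylation of the stabilised 1,3-diketone enolate takes place on the face opposite the adjacent dioxolanyl group, so the quaternary centre (future C8a) carries methyl trans and the enoyl group cis to the C1 unit on the neighbouring carbon.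

**Step 8**
Reactants: 14 (2R,3S,4S)-2-[(2E)-but-2-enoyl]-3-(1,3-dioxolan-2-yl)-4-hydroxy-2-methyl-4-(propan-2-yl)cyclopentan-1-one; 15 water; 16 3-bromo-2-methylprop-1-ene
Product: 18 (2R,3R,4S)-2-[(2E)-but-2-enoyl]-4-hydroxy-3-[(1R)-1-hydroxy-3-methylbut-3-en-1-yl]-2-methyl-4-(propan-2-yl)cyclopentan-1-one, via keto aldehyde 17 (not isolated)
Conditions: Amberlyst-15, THF/H2O, rt; filter; then In powder, methallyl bromide, THF/H2O, rt
Reagents that add atoms: water, O; 3-bromo-2-methylprop-1-ene, CC(=C)CBr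
Why: Acetal hydrolysis unmasks the aldehyde, and aldehyde-selective indium Barbier allylation in water proceeds through a chelate of indium with the aldehyde oxygen and the cis tertiary hydroxyl, the allyl group attacking the face remote from the cis enoyl substituent to give the 1,3-anti diol, i.e. the (R)-carbinol (future C4).

**Step 9**
Reactants: 18 (2R,3R,4S)-2-[(2E)-but-2-enoyl]-4-hydroxy-3-[(1R)-1-hydroxy-3-methylbut-3-en-1-yl]-2-methyl-4-(propan-2-yl)cyclopentan-1-one
Product: 19 (3S,3aR,4R,8aR)-3,4-dihydroxy-6,8a-dimethyl-3-(propan-2-yl)-2,3,3a,4,5,8a-hexahydroazulene-1,8-dione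
Conditions: Hoveyda–Grubbs II (5 mol %), toluene (5 mM), 80 °C
Reagents that add atoms: none
Why: Ring-closing metathesis between the crotonyl double bond and the 1,1-disubstituted olefin closes the seven-membered ring as the trisubstituted enone; the cis side chains set in steps 6 and 7 dictate the cis ring fusion and no stereocentre changes.

**Step 10**
Reactants: 19 (3S,3aR,4R,8aR)-3,4-dihydroxy-6,8a-dimethyl-3-(propan-2-yl)-2,3,3a,4,5,8a-hexahydroazulene-1,8-dione
Product: 21 (1R,3S,3aR,4R,8R,8aR)-6,8a-dimethyl-3-(propan-2-yl)-1,2,3,3a,4,5,8,8a-octahydroazulene-1,3,4,8-tetrol, via triol enone 20 (not isolated)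
Conditions: Me4NBH(OAc)3 (6 equiv), MeCN/AcOH 1:1, −30 to 0 °C
Reagents that add atoms: none
Why: Evans–Saksena reduction delivers hydride intramolecularly, first from the boron bound to the tertiary C3–OH to the β-hydroxy ring ketone (1,3-anti, C1–OH trans to C3–OH), then from the new C1 alkoxide on the α-face to the enone carbonyl (1,2-reduction, 1,3-anti), setting C1 and C8.

**Step 11**
Reactants: 21 (1R,3S,3aR,4R,8R,8aR)-6,8a-dimethyl-3-(propan-2-yl)-1,2,3,3a,4,5,8,8a-octahydroazulene-1,3,4,8-tetrol; 22 (2Z)-2-methylbut-2-enoic acid (angelic acid)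
Product: 24 (1R,3S,3aR,4R,8R,8aR)-1,3-dihydroxy-6,8a-dimethyl-3-(propan-2-yl)-1,2,3,3a,4,5,8,8a-octahydroazulene-4,8-diyl bis[(2Z)-2-methylbut-2-enoate] (CNP0249167.1), via mixed angelic trichlorobenzoic anhydride 23 (not isolated)
Conditions: angelic acid (3 equiv), 2,4,6-Cl3C6H2COCl, Et3N, toluene, rt; then 21, toluene, 75 °C (no DMAP)
Reagents that add atoms: (2Z)-2-methylbut-2-enoic acid, C/C=C(/C)C(=O)O
Why: Yamaguchi-type esterification through the preformed mixed anhydride (DMAP-free to keep the Z geometry) acylates the two accessible secondary hydroxyls (C4 and allylic C8), while the tertiary C3–OH and the C1–OH, shielded by the cis angular methyl and the cis-1,3 isopropyl group, stay free.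

**Compound list**
1 | (4S)-4-{[tert-butyl(dimethyl)silyl]oxy}cyclopent-2-en-1-one | CC(C)(C)[Si](C)(C)O[C@H]1CC(=O)C=C1 | starting material
2 | isopropylmagnesium chloride | CC(C)[Mg]Cl | starting material
3 | (1S,4S)-4-{[tert-butyl(dimethyl)silyl]oxy}-1-(propan-2-yl)cyclopent-2-en-1-ol (OH cis to OTBS) | CC(C)(C)[Si](C)(C)O[C@H]1C[C@](O)(C(C)C)C=C1 | intermediate
4 | (1S,4S)-1-(propan-2-yl)cyclopent-2-ene-1,4-diol (cis-diol) | O[C@H]1C[C@](O)(C(C)C)C=C1 | intermediate
5 | (4S)-4-hydroxy-4-(propan-2-yl)cyclopent-2-en-1-one | O=C1C[C@](O)(C(C)C)C=C1 | intermediate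
6 | iodine | II | starting material
7 | (4S)-4-hydroxy-2-iodo-4-(propan-2-yl)cyclopent-2-en-1-one | O=C1C[C@](O)(C(C)C)C=C1I | intermediate
8 | tributyl[(1E)-prop-1-en-1-yl]stannane | C/C=C/[Sn](CCCC)(CCCC)CCCC | starting material
9 | carbon monoxide | [C-]#[O+] | starting material
10 | (4S)-2-[(2E)-but-2-enoyl]-4-hydroxy-4-(propan-2-yl)cyclopent-2-en-1-one | O=C1C[C@](O)(C(C)C)C=C1C(=O)/C=C/C | intermediate
11 | 1,3-dioxolane | C1COCO1 | starting material
12 | (2S,3S,4S)-2-[(2E)-but-2-enoyl]-3-(1,3-dioxolan-2-yl)-4-hydroxy-4-(propan-2-yl)cyclopentan-1-one (trans-diketo tautomer shown) | C1(OCCO1)[C@@H]2[C@@](O)(C(C)C)CC(=O)[C@H]2C(=O)/C=C/C | intermediate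
13 | iodomethane | CI | starting material
14 | (2R,3S,4S)-2-[(2E)-but-2-enoyl]-3-(1,3-dioxolan-2-yl)-4-hydroxy-2-methyl-4-(propan-2-yl)cyclopentan-1-one | C1(OCCO1)[C@@H]2[C@@](O)(C(C)C)CC(=O)[C@]2(C)C(=O)/C=C/C | intermediate
15 | water | O | starting material
16 | 3-bromo-2-methylprop-1-ene | CC(=C)CBr | starting material
17 | (1S,2R,5S)-2-[(2E)-but-2-enoyl]-5-hydroxy-2-methyl-3-oxo-5-(propan-2-yl)cyclopentane-1-carbaldehyde | O=C[C@@H]1[C@@](O)(C(C)C)CC(=O)[C@]1(C)C(=O)/C=C/C | intermediate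
18 | (2R,3R,4S)-2-[(2E)-but-2-enoyl]-4-hydroxy-3-[(1R)-1-hydroxy-3-methylbut-3-en-1-yl]-2-methyl-4-(propan-2-yl)cyclopentan-1-one | C=C(C)C[C@@H](O)[C@@H]1[C@@](O)(C(C)C)CC(=O)[C@]1(C)C(=O)/C=C/C | intermediate
19 | (3S,3aR,4R,8aR)-3,4-dihydroxy-6,8a-dimethyl-3-(propan-2-yl)-2,3,3a,4,5,8a-hexahydroazulene-1,8-dione | O[C@@H]1CC(C)=CC(=O)[C@@]2(C)C(=O)C[C@](O)(C(C)C)[C@@H]12 | intermediate
20 | (1R,3S,3aR,4R,8aR)-1,3,4-trihydroxy-6,8a-dimethyl-3-(propan-2-yl)-1,2,3,3a,4,5-hexahydroazulen-8(8aH)-one | O[C@@H]1CC(C)=CC(=O)[C@@]2(C)[C@H](O)C[C@](O)(C(C)C)[C@@H]12 | intermediate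
21 | (1R,3S,3aR,4R,8R,8aR)-6,8a-dimethyl-3-(propan-2-yl)-1,2,3,3a,4,5,8,8a-octahydroazulene-1,3,4,8-tetrol | O[C@@H]1CC(C)=C[C@@H](O)[C@@]2(C)[C@H](O)C[C@](O)(C(C)C)[C@@H]12 | intermediate
22 | (2Z)-2-methylbut-2-enoic acid (angelic acid) | C/C=C(/C)C(=O)O | starting material
23 | (2Z)-2-methylbut-2-enoic 2,4,6-trichlorobenzoic anhydride | C/C=C(/C)C(=O)OC(=O)c1c(Cl)cc(Cl)cc1Cl | intermediate
24 | (1R,3S,3aR,4R,8R,8aR)-1,3-dihydroxy-6,8a-dimethyl-3-(propan-2-yl)-1,2,3,3a,4,5,8,8a-octahydroazulene-4,8-diyl bis[(2Z)-2-methylbut-2-enoate] | C/C=C(/C)C(=O)O[C@@H]1CC(C)=C[C@@H](OC(=O)/C(C)=C\C)[C@@]2(C)[C@H](O)C[C@](O)(C(C)C)[C@@H]12 | target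

**Totals**
Total step count: 11. Longest linear sequence: 11 steps (from 1).

**Three steps most likely to fail**

Step 6 (radical addition). The dioxolanyl radical may also add to the crotonyl group, the product may add a second time, or the facial selectivity next to the quaternary carbinol may be poor. The fallback changes the order of acylation and radical addition; it sets out from 5 and comes back at 12, so steps 4 and 5 are not needed. Enone 5, which has only one acceptor site, is irradiated with the decatungstate catalyst in 1,3-dioxolane to give (3S,4S)-3-(1,3-dioxolan-2-yl)-4-hydroxy-4-(propan-2-yl)cyclopentan-1-one F1. Its C2 boron enolate (Bu2BOTf, i-Pr2NEt; the C5 side is blocked by the neighbouring borylated tertiary carbinol) is added to (E)-but-2-enal to give (2R,3S,4S)-3-(1,3-dioxolan-2-yl)-4-hydroxy-2-[(2E)-1-hydroxybut-2-en-1-yl]-4-(propan-2-yl)cyclopentan-1-one F2 as a mixture of carbinol epimers. Dess–Martin oxidation of the allylic alcohol then gives 12.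

Step 8 (aldehyde release and Barbier allylation). The β-hydroxy aldehyde 17 is acid-sensitive and the chelation control at C4 may be weak.

Step 11 (bis-angeloylation). The C1–OH may compete with the C8–OH, and the angelate may isomerise to tiglate under forcing conditions. The fallback sets out from 19 and comes back at 24; it acylates before the ring ketone is reduced. A reagent-controlled CBS reduction (oxazaborolidine enantiomer chosen to deliver hydride to the α-face, catecholborane, −78 °C) reduces only the enone to give (3S,3aR,4R,8R,8aS)-3,4,8-trihydroxy-6,8a-dimethyl-3-(propan-2-yl)-2,3,3a,4,5,8-hexahydroazulen-1(8aH)-one F3. Its only two secondary hydroxyls are angeloylated as in step 11 to give (3S,3aR,4R,8R,8aS)-3-hydroxy-6,8a-dimethyl-1-oxo-3-(propan-2-yl)-1,2,3,3a,4,5,8,8a-octahydroazulene-4,8-diyl bis[(2Z)-2-methylbut-2-enoate] F4. Me4NBH(OAc)3, directed by the tertiary hydroxyl, then reduces the ring ketone to give 24.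

**Further compounds**
F1 | step 6 | (3S,4S)-3-(1,3-dioxolan-2-yl)-4-hydroxy-4-(propan-2-yl)cyclopentan-1-one | C1(OCCO1)[C@@H]2[C@@](O)(C(C)C)CC(=O)C2
F2 | step 6 | (2R,3S,4S)-3-(1,3-dioxolan-2-yl)-4-hydroxy-2-[(2E)-1-hydroxybut-2-en-1-yl]-4-(propan-2-yl)cyclopentan-1-one (carbinol epimers) | C1(OCCO1)[C@@H]2[C@@](O)(C(C)C)CC(=O)[C@H]2C(O)/C=C/C
F3 | step 11 | (3S,3aR,4R,8R,8aS)-3,4,8-trihydroxy-6,8a-dimethyl-3-(propan-2-yl)-2,3,3a,4,5,8-hexahydroazulen-1(8aH)-one | O[C@@H]1CC(C)=C[C@@H](O)[C@@]2(C)C(=O)C[C@](O)(C(C)C)[C@@H]12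
F4 | step 11 | (3S,3aR,4R,8R,8aS)-3-hydroxy-6,8a-dimethyl-1-oxo-3-(propan-2-yl)-1,2,3,3a,4,5,8,8a-octahydroazulene-4,8-diyl bis[(2Z)-2-methylbut-2-enoate] | C/C=C(/C)C(=O)O[C@@H]1CC(C)=C[C@@H](OC(=O)/C(C)=C\C)[C@@]2(C)C(=O)C[C@](O)(C(C)C)[C@@H]12
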